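## Structural features

The target is a flavone: a benzo-fused 4-pyranone (ring A fused to ring C through C4a–C8a) that carries an aryl group (ring B) on C2 through the C2–C1' bond. Ring A has methoxy groups on C7 and C8, so C8a–O1, C8 and C7 form a contiguous 1,2,3-trioxygenated edge, and C4a is the only carbon ortho to O1 that bears no oxygen. Ring B is a 3,4,5-trioxygenated phenyl ring in which only the 3'-oxygen is a free phenol, so ring B is unsymmetrical and its single OH must stay distinguishable from four methyl ethers to the end. There is no stereocentre, and the molecule is planar and achiral. The sensitive points are the free phenol, the 4'-methoxy group flanked by two oxygens (the one most easily lost to Lewis acids) and the C2=C3–C4=O enone of ring C (conjugate addition, reduction). The real difficulty is ring C: C4 must sit at ketone level between C4a and C3, C2 must be bonded to both O1 and ring B, and the closure must be six-membered and not the five-membered (aurone) mode. The key step exploits the salicyloyl relationship O1–C8a–C4a–C4: with C4 as a formyl group, the phenolic oxygen that ends as O1 steers a metal into the C4–H bond. C3 is then inserted as a carbene carbon that already carries C2 and ring B, which gives the 1,3-dicarbonyl at exactly the oxidation level of the flavone.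

## Logic of the disconnections

In one sentence: ring C is made by inserting the carbene carbon of 3 into the formyl C–H bond of 4 under catalysis by trivalent rhodium, followed by loss of water.

7 to 6. The bond cut is the O–CH2 bond of a benzyl ether on the 3'-oxygen. The lone phenol must be masked during the strongly basic ylide formation and is set free last. The gain is a precursor without an acidic proton. The forward step must cleave the benzylic C–O bond without reducing C2=C3 or C4=O of ring C and without touching the four methyl ethers.

6 to 5. The bond cut is O1–C2, with C2 returned to a ketone and C3 to a methylene group. Ring C is thereby opened to an ortho-hydroxyaryl 1,3-diketone. The forward step is a cyclodehydration that needs only acid. Because C3 is already bonded to both C4 and C2, only the six-membered closure is possible.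

5 to 3 + 4 (key disconnection). The bond cut is C3–C4. C4 becomes the formyl carbon of 4 and C3 the ylide (carbene) carbon of 3. This splits the molecule into two pieces of similar size, each one step or none from a purchasable arene, and places ring A and ring B in separate building blocks. The forward step must activate the formyl C–H bond in preference to every aryl C–H bond, and it must be redox-neutral, since 5 already has the oxidation level of the flavone.

3 to 2. The bond cut is C2–C3 (acyl carbon to ylide carbon). C3 comes from a one-carbon sulfoxonium ylide reagent and C2 from the ester carbonyl of 2. The forward step is an acyl substitution by a carbon nucleophile under strong base, which is why the phenol is already protected.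

2 to 1. The bond cut is the O–benzyl bond. 1 already carries the complete, unsymmetrical oxygenation pattern of ring B with the one free OH in the right place. The forward step is a simple O-alkylation.

## Other disconnections considered

Alternative 1: (the first that comes to mind) Cut C2–C3 and O1–C2. A Claisen–Schmidt condensation of 1-(2-hydroxy-3,4-dimethoxyphenyl)ethan-1-one A1 with 3-(benzyloxy)-4,5-dimethoxybenzaldehyde A2 would give the 2'-hydroxychalcone A3. Oxidative cyclisation of A3 (I2 in DMSO, hot) would then give 6. This is the default plan, so it fails the first test. The chalcone also stands two hydrogens above the flavone, so a stoichiometric oxidant is needed at high temperature in the presence of two electron-rich arenes, with ring iodination as a plausible side reaction. It saves no step (benzylation, aldol, oxidation, debenzylation). The chosen plan reaches the same ring C at the correct oxidation level without any oxidant.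

Alternative 2: Cut C4a–C4, C3–C4 and O1–C2. A carbonylative Sonogashira coupling of 6-iodo-2,3-dimethoxyphenol A5 with carbon monoxide and 1-(benzyloxy)-5-ethynyl-2,3-dimethoxybenzene A6 (PdCl2(PPh3)2, amine base) would be followed by 6-endo closure of the ynone to 6. The three-component idea is attractive, but the building blocks are costly. A5 would have to be made from 2,3-dimethoxyphenol A4, where electrophilic iodination is expected to favour the position para to the OH, so a protection, directed lithiation, iodination and deprotection sequence would be needed. A6 needs a homologation of A2. The key step also has two inherent ambiguities: coupling without carbon monoxide uptake (leading to a 2-arylbenzofuran) and 5-exo closure of the ynone (aurone). The chosen plan is about half as long and has no ring-size ambiguity.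

Alternative 3: Cut C4–C4a and O1–C2. Conjugate addition of A4 to methyl 3-[3-(benzyloxy)-4,5-dimethoxyphenyl]prop-2-ynoate A7 and saponification would give (Z)-3-[3-(benzyloxy)-4,5-dimethoxyphenyl]-3-(2,3-dimethoxyphenoxy)prop-2-enoic acid A8. An intramolecular Friedel–Crafts acylation of A8 (P2O5 in MeSO3H) at the only free ortho position of ring A would close ring C to 6. The ring A regiochemistry is secure. However, the acylium ion has a second nucleophile within reach, the C2'/C6' positions of ring B, each activated by an ortho and a para oxygen, which would lead to an indenone. The alkene geometry must also place the acid cis to the aryloxy group, and the strongly acidic medium endangers the benzyl ether and the 4'-methoxy group. With the preparation of A7 it is also longer than the chosen plan.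

Key step: step 3

Remark: compounds 1 and 4 are assumed to be purchasable. The target has no stereocentre, so the SMILES of the route carry no stereodescriptors.

## Steps

Step 1
Reactants: 1 methyl 3-hydroxy-4,5-dimethoxybenzoate
Product: 2 methyl 3-(benzyloxy)-4,5-dimethoxybenzoate
Conditions: BnBr (1.2 equiv), K2CO3 (2 equiv), DMF, 60 °C
Reagents that add atoms: benzyl bromide, BrCc1ccccc1
Why: Williamson ether synthesis (SN2 O-alkylation of the phenoxide); the ester and methyl ethers are inert, and the benzyl ether should withstand the strong base of step 2 and the acid of step 3.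

Step 2
Reactants: 2 methyl 3-(benzyloxy)-4,5-dimethoxybenzoate
Product: 3 1-[3-(benzyloxy)-4,5-dimethoxyphenyl]-2-[dimethyl(oxo)-λ6-sulfanylidene]ethan-1-one (aroyl sulfoxonium ylide)
Conditions: Me3S(O)I (3 equiv), KOtBu (3 equiv), THF, reflux, 2 h; then 2, THF, reflux
Reagents that add atoms: trimethylsulfoxonium iodide, C[S+](C)(C)=O.[I-]
Why: Corey–Chaykovsky-type acylation of dimethylsulfoxonium methylide by an ester (nucleophilic acyl substitution); the β-keto sulfoxonium salt formed first is deprotonated at once to the stabilised ylide, which prevents a second addition and should give 3 as a bench-stable carbene surrogate.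

Step 3
Reactants: 3 1-[3-(benzyloxy)-4,5-dimethoxyphenyl]-2-[dimethyl(oxo)-λ6-sulfanylidene]ethan-1-one; 4 2-hydroxy-3,4-dimethoxybenzaldehyde
Product: 6 2-[3-(benzyloxy)-4,5-dimethoxyphenyl]-7,8-dimethoxy-4H-chromen-4-one (3'-benzyloxy-4',5',7,8-tetramethoxyflavone), via 1,3-diketone 5 (not isolated)
Conditions: 4 (1.0 equiv), 3 (1.3 equiv), [Cp*RhCl2]2 (2.5 mol %), AgSbF6 (10 mol %), PivOH (1 equiv), ClCH2CH2Cl, 90 °C; then p-TsOH·H2O (20 mol %), 90 °C
Reagents that add atoms: none
Why: The cationic Cp*Rh species (trivalent rhodium) binds the phenoxide of 4 and cleaves the neighbouring formyl C–H bond by concerted metalation–deprotonation to a five-membered acyl rhodacycle. Ylide 3 then binds through carbon and loses DMSO to give a rhodium carbene; 1,1-migratory insertion of the acyl group and protonolysis form the C3–C4 bond and release 5 with rhodium still trivalent, so no oxidant is needed. The closest known reaction type is the redox-neutral, trivalent-rhodium-catalysed formyl C–H acylmethylation and annulation of salicylaldehydes with sulfoxonium ylides to give chromones. Ring C closes when the phenol OH of 5 adds to the distal aroyl carbonyl (6-exo-trig) and acid removes water; a five-membered closure is not available because C3 is already bonded to C4 and C2. No stereocentre is formed. The selectivity needed is activation of the formyl C–H bond in preference to aryl C–H bonds, above all the ortho C–H bonds of the aroyl ring of 3 that the ylide carbonyl could direct; the anionic phenoxide chelate secures it by holding rhodium next to the weak formyl C–H bond, and a modest excess of 3 covers any loss. The ring A pattern is fixed by 4, because the oxygen that directs the metal is the one that becomes O1. The benzyl and methyl ethers should be inert to these mildly acidic, non-reducing conditions.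

Step 4
Reactants: 6 2-[3-(benzyloxy)-4,5-dimethoxyphenyl]-7,8-dimethoxy-4H-chromen-4-one
Product: 7 2-(3-hydroxy-4,5-dimethoxyphenyl)-7,8-dimethoxy-4H-chromen-4-one (3'-hydroxy-4',5',7,8-tetramethoxyflavone)
Conditions: H2 (1 atm), 10% Pd/C, EtOAc–MeOH, rt, stopped when 6 is consumed
Reagents that add atoms: none
Why: Hydrogenolysis of a benzyl aryl ether over palladium on carbon; the benzylic C–O bond should be cleaved much faster than the conjugated C2=C3 bond of the vinylogous ester is hydrogenated at room temperature and 1 atm, and the methyl ethers are untouched.

## Compound list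

1 | methyl 3-hydroxy-4,5-dimethoxybenzoate | COC(=O)c1cc(O)c(OC)c(OC)c1 | starting material
2 | methyl 3-(benzyloxy)-4,5-dimethoxybenzoate | COC(=O)c1cc(OCc2ccccc2)c(OC)c(OC)c1 | intermediate
3 | 1-[3-(benzyloxy)-4,5-dimethoxyphenyl]-2-[dimethyl(oxo)-λ6-sulfanylidene]ethan-1-one | CS(C)(=O)=CC(=O)c1cc(OCc2ccccc2)c(OC)c(OC)c1 | intermediate
4 | 2-hydroxy-3,4-dimethoxybenzaldehyde | COc1ccc(C=O)c(O)c1OC | starting material
5 | 1-[3-(benzyloxy)-4,5-dimethoxyphenyl]-3-(2-hydroxy-3,4-dimethoxyphenyl)propane-1,3-dione | COc1ccc(C(=O)CC(=O)c2cc(OCc3ccccc3)c(OC)c(OC)c2)c(O)c1OC | intermediate (not isolated)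
6 | 2-[3-(benzyloxy)-4,5-dimethoxyphenyl]-7,8-dimethoxy-4H-chromen-4-one | COc1cc(-c2cc(=O)c3ccc(OC)c(OC)c3o2)cc(OCc2ccccc2)c1OC | intermediate
7 | 2-(3-hydroxy-4,5-dimethoxyphenyl)-7,8-dimethoxy-4H-chromen-4-one | COc1cc(-c2cc(=O)c3ccc(OC)c(OC)c3o2)cc(O)c1OC | target

## Step count and risks

Total step count: 4. Longest linear sequence: 4 steps (1 to 2 to 3 to 6 to 7); 4 enters at step 3.

Step 3 (key step). Most likely to go wrong: carbonyl-directed C–H activation of the aroyl ring of 3 with self-annulation of the ylide, decarbonylation of the acyl rhodium intermediate at 90 °C, or catalyst inhibition by chelation of rhodium between the phenoxide and the neighbouring 3-methoxy oxygen of 4. Each would consume 3 or stall the turnover before the C3–C4 bond is formed. Fallback, from 2 back to the route at 6: ester 2 would be condensed with the lithium dianion of purchased 1-(2-hydroxy-3,4-dimethoxyphenyl)ethan-1-one F1 (LiN(SiMe3)2, 3 equiv, THF, −78 °C to rt) in a crossed Claisen condensation. This gives the same diketone 5, which would be closed to 6 with p-TsOH·H2O in toluene at 90 °C. C3 then comes from the methyl ketone and the C2–C3 bond is made in place of C3–C4.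

Step 2. Most likely to go wrong: slow or incomplete acyl substitution at the electron-rich ester, so that the ylide reagent decomposes in refluxing THF before 2 is consumed. Fallback, from 2 back to the route at 3: saponification of 2 (LiOH, THF–H2O) would give 3-(benzyloxy)-4,5-dimethoxybenzoic acid F2. Oxalyl chloride with catalytic DMF in CH2Cl2 would convert F2 into 3-(benzyloxy)-4,5-dimethoxybenzoyl chloride F3. Adding F3 at 0 °C to an excess of preformed dimethylsulfoxonium methylide in THF should give 3 through a far more reactive acyl donor.

Step 4. Most likely to go wrong: over-reduction of the C2=C3 bond of ring C once the benzyl group is gone, or slow hydrogenolysis through poisoning of the palladium surface by sulfur traces carried over from step 3. Fallback, from 1 back to the route at 7, avoiding any reductive step: 1 would be protected with chloromethyl methyl ether (iPr2NEt, CH2Cl2) as methyl 3,4-dimethoxy-5-(methoxymethoxy)benzoate F4. The conditions of step 2 would convert F4 into 1-[3,4-dimethoxy-5-(methoxymethoxy)phenyl]-2-[dimethyl(oxo)-λ6-sulfanylidene]ethan-1-one F5. The conditions of step 3 would join F5 with 4 to give 2-[3,4-dimethoxy-5-(methoxymethoxy)phenyl]-7,8-dimethoxy-4H-chromen-4-one F6. HCl in MeOH at 50 °C would then cleave the acetal of F6 to 7.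

## Further compounds

F1 | step 3 | 1-(2-hydroxy-3,4-dimethoxyphenyl)ethan-1-one | CC(=O)c1ccc(OC)c(OC)c1O
F2 | step 2 | 3-(benzyloxy)-4,5-dimethoxybenzoic acid | COc1cc(C(=O)O)cc(OCc2ccccc2)c1OC
F3 | step 2 | 3-(benzyloxy)-4,5-dimethoxybenzoyl chloride | COc1cc(C(=O)Cl)cc(OCc2ccccc2)c1OC
F4 | step 4 | methyl 3,4-dimethoxy-5-(methoxymethoxy)benzoate | COCOc1cc(C(=O)OC)cc(OC)c1OC
F5 | step 4 | 1-[3,4-dimethoxy-5-(methoxymethoxy)phenyl]-2-[dimethyl(oxo)-λ6-sulfanylidene]ethan-1-one | COCOc1cc(C(=O)C=S(C)(C)=O)cc(OC)c1OC
F6 | step 4 | 2-[3,4-dimethoxy-5-(methoxymethoxy)phenyl]-7,8-dimethoxy-4H-chromen-4-one | COCOc1cc(-c2cc(=O)c3ccc(OC)c(OC)c3o2)cc(OC)c1OC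
A1 | alternative 1 | 1-(2-hydroxy-3,4-dimethoxyphenyl)ethan-1-one | CC(=O)c1ccc(OC)c(OC)c1O
A2 | alternative 1 | 3-(benzyloxy)-4,5-dimethoxybenzaldehyde | COc1cc(C=O)cc(OCc2ccccc2)c1OC
A3 | alternative 1 | (E)-3-[3-(benzyloxy)-4,5-dimethoxyphenyl]-1-(2-hydroxy-3,4-dimethoxyphenyl)prop-2-en-1-one | COc1ccc(C(=O)/C=C/c2cc(OCc3ccccc3)c(OC)c(OC)c2)c(O)c1OC
A4 | alternative 2 | 2,3-dimethoxyphenol | COc1cccc(O)c1OC
A5 | alternative 2 | 6-iodo-2,3-dimethoxyphenol | COc1ccc(I)c(O)c1OC
A6 | alternative 2 | 1-(benzyloxy)-5-ethynyl-2,3-dimethoxybenzene | C#Cc1cc(OC)c(OC)c(OCc2ccccc2)c1
A7 | alternative 3 | methyl 3-[3-(benzyloxy)-4,5-dimethoxyphenyl]prop-2-ynoate | COC(=O)C#Cc1cc(OC)c(OC)c(OCc2ccccc2)c1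
A8 | alternative 3 | (Z)-3-[3-(benzyloxy)-4,5-dimethoxyphenyl]-3-(2,3-dimethoxyphenoxy)prop-2-enoic acid | OC(=O)/C=C(\Oc1cccc(OC)c1OC)c1cc(OC)c(OC)c(OCc2ccccc2)c1
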